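**Retrosynthetic overview**
1. The ester C–O bond is not made by acylation: the aryl carboxylate opens a trisubstituted epoxide by SN2 at the future C6 (inversion), which sets C6 and frees the C7 tertiary alcohol in one step.
2. C7 comes from a Sharpless epoxidation of a commercial (Z)-enynol; an acetylide alkylation adds a furyl alkyne (the furan is a latent C3 ketone plus acrylic acid).
3. Ring A (carbocycle) is formed first: 6-exo-dig enolate–alkyne carbocyclisation of an acyclic keto-yne, the resulting dienolate being trapped with CH2O to install C1.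
4. Ring B (pyran) is formed last: oxidative opening of the furan gives a 4-oxo-2-enal whose ketone is captured by the C1 hydroxyl (cyclodehydration).
5. End game: Pinnick oxidation to the acrylic acid, then one acid step frees the catechol and the C7 hydroxyl.

Assumption: (2Z)-3-methylpent-2-en-4-yn-1-ol, 2-ethynylfuran and 2,3,4-trimethoxy-6-methylbenzaldehyde are taken as commercially available.
Shorthand: "ester of acid 5" means the 4-methoxy-6-methyl-2,2-diphenyl-1,3-benzodioxole-5-carboxylate; locants C1–C8a are the isochromene locants of the target.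

**Step 1**
Reactants: 1 2,3,4-trimethoxy-6-methylbenzaldehyde
Product: 2 2,3,4-trihydroxy-6-methylbenzaldehyde
Conditions: BBr3 (3.5 equiv), CH2Cl2, −78 → 25 °C; then H2O
Reagents that add atoms: none
Why: BBr3 ether cleavage removes all three aryl methyl groups while the aldehyde survives at low temperature; no stereocentre is involved.

**Step 2**
Reactants: 2 2,3,4-trihydroxy-6-methylbenzaldehyde
Product: 3 4-hydroxy-6-methyl-2,2-diphenyl-1,3-benzodioxole-5-carbaldehyde
Conditions: Ph2CCl2 (1.1 equiv), K2CO3 (2.2 equiv), MeCN, 25 → 60 °C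
Reagents that add atoms: dichlorodiphenylmethane, ClC(Cl)(c1ccccc1)c1ccccc1
Why: Double O-alkylation (ketalisation) takes the 3,4-catechol pair because the 2-OH is locked in a hydrogen bond to the aldehyde and is the poorest nucleophile.

**Step 3**
Reactants: 3 4-hydroxy-6-methyl-2,2-diphenyl-1,3-benzodioxole-5-carbaldehyde
Product: 4 4-methoxy-6-methyl-2,2-diphenyl-1,3-benzodioxole-5-carbaldehyde
Conditions: MeI (1.5 equiv), K2CO3, DMF, 50 °C
Reagents that add atoms: iodomethane, CI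
Why: Williamson O-methylation of the one remaining phenol gives the 2-methoxy group of the target's acid part.

**Step 4**
Reactants: 4 4-methoxy-6-methyl-2,2-diphenyl-1,3-benzodioxole-5-carbaldehyde
Product: 5 4-methoxy-6-methyl-2,2-diphenyl-1,3-benzodioxole-5-carboxylic acid
Conditions: NaClO2, NaH2PO4, 2-methyl-2-butene, t-BuOH–H2O, 25 °C
Reagents that add atoms: sodium chlorite, [Na+].[O-]Cl=O
Why: Pinnick oxidation converts the hindered aldehyde into the acid without touching the ketal or the ethers.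

**Step 5**
Reactants: 6 (2Z)-3-methylpent-2-en-4-yn-1-ol
Product: 7 [(2S,3R)-3-ethynyl-3-methyloxiran-2-yl]methanol
Conditions: Ti(OiPr)4 (10 mol%), L-(+)-diethyl tartrate (12 mol%), t-BuOOH (2 equiv), 4 Å MS, CH2Cl2, −20 °C
Reagents that add atoms: tert-butyl hydroperoxide, CC(C)(C)OO
Why: Sharpless asymmetric epoxidation of a 3,3-disubstituted (Z)-allylic alcohol is reagent-controlled, and L-(+)-tartrate gives the (2S,3R)-epoxide (same facial sense as nerol), which fixes the future C7 and places the epoxide oxygen for the later inversion at C6.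

**Step 6**
Reactants: 7 [(2S,3R)-3-ethynyl-3-methyloxiran-2-yl]methanol; 8 2-ethynylfuran
Product: 11 2-{3-[(2S,3R)-3-ethynyl-3-methyloxiran-2-yl]prop-1-yn-1-yl}furan, via epoxy triflate 9 (not isolated), via lithium furylethynide 10 (not isolated)
Conditions: 7, Tf2O (1.05 equiv), 2,6-lutidine, CH2Cl2, −78 °C; 8 (2 equiv), n-BuLi, THF, −78 °C; combine, THF–DMPU, −78 → −20 °C
Reagents that add atoms: none
Why: SN2 alkylation of an acetylide by a primary glycidyl-type triflate is much faster at −78 °C than epoxide opening (no Lewis acid present), and the more acidic furyl alkyne keeps the substrate's own terminal alkyne protonated; both stereocentres are untouched.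

**Step 7**
Reactants: 11 2-{3-[(2S,3R)-3-ethynyl-3-methyloxiran-2-yl]prop-1-yn-1-yl}furan; 5 4-methoxy-6-methyl-2,2-diphenyl-1,3-benzodioxole-5-carboxylic acid
Product: 12 (4R,5R)-1-(furan-2-yl)-5-hydroxy-5-methylhepta-1,6-diyn-4-yl ester of acid 5
Conditions: 5 (1.3 equiv), Cs2CO3 (0.15 equiv), DMF, 85 °C
Reagents that add atoms: none
Why: In this base-catalysed acid–epoxide addition the carboxylate of 5 attacks the less substituted oxirane carbon by SN2 (the tertiary propargylic carbon is blocked), so C6 is set by clean inversion and the hindered ester is made by O-alkylation instead of acyl transfer, with the tertiary alcohol appearing unprotected.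

**Step 8**
Reactants: 12 (4R,5R)-1-(furan-2-yl)-5-hydroxy-5-methylhepta-1,6-diyn-4-yl ester of acid 5
Product: 14 (4R,5S)-1-(furan-2-yl)-5-hydroxy-5-methyl-6-oxohept-1-yn-4-yl ester of acid 5, via cyclic enol carbonate 13 (not isolated)
Conditions: AgOAc (10 mol%), DBU (1 equiv), CO2 (1 atm), MeCN, 25 °C; then H2O, 50 °C
Reagents that add atoms: water, O
Why: CO2-promoted Markovnikov hydration of a tertiary propargylic alcohol: the carbonate formed on the free hydroxyl adds 5-exo-dig only to its own alkyne, and hydrolysis with loss of CO2 gives the methyl ketone while the furyl alkyne stays intact (the descriptor at C5 changes only through CIP priorities).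

**Step 9**
Reactants: 14 (4R,5S)-1-(furan-2-yl)-5-hydroxy-5-methyl-6-oxohept-1-yn-4-yl ester of acid 5
Product: 15 (4R,5S)-1-(furan-2-yl)-5-methyl-6-oxo-5-(triethylsilyloxy)hept-1-yn-4-yl ester of acid 5
Conditions: Et3SiOTf (1.3 equiv), 2,6-lutidine, CH2Cl2, −78 → 0 °C
Reagents that add atoms: triethylsilyl trifluoromethanesulfonate, CC[Si](CC)(CC)OS(=O)(=O)C(F)(F)F
Why: Silyl triflate silylation of the tertiary α-hydroxyl removes the alkoxide that would otherwise add to the furyl alkyne in the next step.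

**Step 10**
Reactants: 15 (4R,5S)-1-(furan-2-yl)-5-methyl-6-oxo-5-(triethylsilyloxy)hept-1-yn-4-yl ester of acid 5
Product: 18 (1R,2S)-5-(furan-2-ylmethyl)-4-(hydroxymethyl)-2-methyl-3-oxo-2-(triethylsilyloxy)cyclohex-4-en-1-yl ester of acid 5, via potassium dienolate 16 (not isolated), via hydroxymethyl ketone 17 (not isolated)
Conditions: KN(SiMe3)2 (1.1 equiv), 18-crown-6, THF, −78 → 40 °C; −78 °C, CH2O (gas, from paraformaldehyde); AcOH; then DABCO (0.2 equiv), CH2Cl2, 25 °C
Reagents that add atoms: formaldehyde, C=O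
Why: Proposed new method: the methyl ketone is the only enolisable site, its enolate adds 6-exo-dig to the alkyne at the carbon remote from the furan (the vinyl anion is then furyl-stabilised; closest known type is the base-mediated Conia-ene/KOtBu C-vinylation of ketones with aryl alkynes), internal proton transfer gives the extended dienolate, which takes CH2O at its α-carbon as metal dienolates do, and DABCO moves the double bond into conjugation; C6 and C7 are untouched.

**Step 11**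
Reactants: 18 (1R,2S)-5-(furan-2-ylmethyl)-4-(hydroxymethyl)-2-methyl-3-oxo-2-(triethylsilyloxy)cyclohex-4-en-1-yl ester of acid 5
Product: 21 (6R,7S)-7-methyl-8-oxo-3-[(E)-3-oxoprop-1-en-1-yl]-7-(triethylsilyloxy)-5,6,7,8-tetrahydro-1H-isochromen-6-yl ester of acid 5, via Z keto enal 19 (not isolated), via E keto enal 20 (not isolated)
Conditions: NBS (1.05 equiv), NaHCO3, acetone–H2O, −20 °C; pyridine, 25 °C; then PPTS (10 mol%), 4 Å MS, CH2Cl2, 25 °C
Reagents that add atoms: water, O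
Why: NBS/H2O oxidative ring opening of the 2-alkylfuran gives the 4-oxo-2-enal, pyridine isomerises it to E, and acid-catalysed hemiketalisation and dehydration by the C1 hydroxyl closes ring B as the fully conjugated dienol ether (the thermodynamic sink), leaving the electron-poor enone and the stereocentres alone.

**Step 12**
Reactants: 21 (6R,7S)-7-methyl-8-oxo-3-[(E)-3-oxoprop-1-en-1-yl]-7-(triethylsilyloxy)-5,6,7,8-tetrahydro-1H-isochromen-6-yl ester of acid 5
Product: 22 (2E)-3-[(6R,7S)-6-(ester of acid 5)-7-methyl-8-oxo-7-(triethylsilyloxy)-5,6,7,8-tetrahydro-1H-isochromen-3-yl]prop-2-enoic acid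
Conditions: NaClO2, NaH2PO4, 2-methyl-2-butene (excess), t-BuOH–H2O, 0 → 25 °C
Reagents that add atoms: sodium chlorite, [Na+].[O-]Cl=O
Why: Pinnick oxidation turns the enal into the (E)-acrylic acid under buffered conditions that spare the silyl ether, ketal and dienol ether (HOCl is scavenged by the alkene).

**Step 13**
Reactants: 22 (2E)-3-[(6R,7S)-6-(ester of acid 5)-7-methyl-8-oxo-7-(triethylsilyloxy)-5,6,7,8-tetrahydro-1H-isochromen-3-yl]prop-2-enoic acid
Product: 23 (2E)-3-[(6R,7S)-6-(3,4-dihydroxy-2-methoxy-6-methylbenzoyloxy)-7-hydroxy-7-methyl-8-oxo-5,6,7,8-tetrahydro-1H-isochromen-3-yl]prop-2-enoic acid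
Conditions: CF3CO2H–CH2Cl2–H2O (10:10:1), 0 → 25 °C
Reagents that add atoms: none
Why: Acid hydrolysis removes the diphenylmethylene ketal and the triethylsilyl ether in one operation, while the hindered aryl ester and the push–pull dienone are stable to acid and no base is used that could eliminate the C6 carboxylate.

**Compound list**
1 | 2,3,4-trimethoxy-6-methylbenzaldehyde | COc1cc(C)c(C=O)c(OC)c1OC | starting material
2 | 2,3,4-trihydroxy-6-methylbenzaldehyde | Cc1cc(O)c(O)c(O)c1C=O | intermediate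
3 | 4-hydroxy-6-methyl-2,2-diphenyl-1,3-benzodioxole-5-carbaldehyde | Cc1cc2OC(c3ccccc3)(c3ccccc3)Oc2c(O)c1C=O | intermediate
4 | 4-methoxy-6-methyl-2,2-diphenyl-1,3-benzodioxole-5-carbaldehyde | COc1c(C=O)c(C)cc2OC(c3ccccc3)(c3ccccc3)Oc12 | intermediate
5 | 4-methoxy-6-methyl-2,2-diphenyl-1,3-benzodioxole-5-carboxylic acid | COc1c(C(=O)O)c(C)cc2OC(c3ccccc3)(c3ccccc3)Oc12 | intermediate
6 | (2Z)-3-methylpent-2-en-4-yn-1-ol | C#C/C(C)=C\CO | starting material
7 | [(2S,3R)-3-ethynyl-3-methyloxiran-2-yl]methanol | OC[C@@H]1O[C@]1(C)C#C | intermediate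
8 | 2-ethynylfuran | C#Cc1ccco1 | starting material
9 | [(2S,3R)-3-ethynyl-3-methyloxiran-2-yl]methyl trifluoromethanesulfonate | FC(F)(F)S(=O)(=O)OC[C@@H]1O[C@]1(C)C#C | intermediate
10 | lithium 2-(furan-2-yl)ethyn-1-ide | [Li+].[C-]#Cc1ccco1 | intermediate
11 | 2-{3-[(2S,3R)-3-ethynyl-3-methyloxiran-2-yl]prop-1-yn-1-yl}furan | o1cccc1C#CC[C@@H]2O[C@]2(C)C#C | intermediate
12 | (4R,5R)-1-(furan-2-yl)-5-hydroxy-5-methylhepta-1,6-diyn-4-yl 4-methoxy-6-methyl-2,2-diphenyl-1,3-benzodioxole-5-carboxylate | COc1c(C(=O)O[C@H](CC#Cc2ccco2)[C@](C)(O)C#C)c(C)cc2OC(c3ccccc3)(c3ccccc3)Oc12 | intermediate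
13 | (1R)-4-(furan-2-yl)-1-[(4S)-4-methyl-5-methylidene-2-oxo-1,3-dioxolan-4-yl]but-3-yn-1-yl 4-methoxy-6-methyl-2,2-diphenyl-1,3-benzodioxole-5-carboxylate | COc1c(C(=O)O[C@H](CC#Cc2ccco2)[C@]2(C)OC(=O)OC2=C)c(C)cc2OC(c3ccccc3)(c3ccccc3)Oc12 | intermediate
14 | (4R,5S)-1-(furan-2-yl)-5-hydroxy-5-methyl-6-oxohept-1-yn-4-yl 4-methoxy-6-methyl-2,2-diphenyl-1,3-benzodioxole-5-carboxylate | COc1c(C(=O)O[C@H](CC#Cc2ccco2)[C@](C)(O)C(C)=O)c(C)cc2OC(c3ccccc3)(c3ccccc3)Oc12 | intermediate
15 | (4R,5S)-1-(furan-2-yl)-5-methyl-6-oxo-5-[(triethylsilyl)oxy]hept-1-yn-4-yl 4-methoxy-6-methyl-2,2-diphenyl-1,3-benzodioxole-5-carboxylate | COc1c(C(=O)O[C@H](CC#Cc2ccco2)[C@](C)(O[Si](CC)(CC)CC)C(C)=O)c(C)cc2OC(c3ccccc3)(c3ccccc3)Oc12 | intermediate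
16 | potassium (5R,6S)-3-(furan-2-ylmethylidene)-5-{[(4-methoxy-6-methyl-2,2-diphenyl-1,3-benzodioxol-5-yl)carbonyl]oxy}-6-methyl-6-[(triethylsilyl)oxy]cyclohex-1-en-1-olate (alkene geometry not fixed) | [K+].COc1c(C(=O)O[C@@H]2CC(=Cc3ccco3)C=C([O-])[C@@]2(C)O[Si](CC)(CC)CC)c(C)cc2OC(c3ccccc3)(c3ccccc3)Oc12 | intermediate
17 | (1R,2S)-5-(furan-2-ylmethylidene)-4-(hydroxymethyl)-2-methyl-3-oxo-2-[(triethylsilyl)oxy]cyclohexyl 4-methoxy-6-methyl-2,2-diphenyl-1,3-benzodioxole-5-carboxylate (C4 epimers and alkene isomers, both erased in the same flask) | COc1c(C(=O)O[C@@H]2CC(=Cc3ccco3)C(CO)C(=O)[C@@]2(C)O[Si](CC)(CC)CC)c(C)cc2OC(c3ccccc3)(c3ccccc3)Oc12 | intermediate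
18 | (1R,2S)-5-(furan-2-ylmethyl)-4-(hydroxymethyl)-2-methyl-3-oxo-2-[(triethylsilyl)oxy]cyclohex-4-en-1-yl 4-methoxy-6-methyl-2,2-diphenyl-1,3-benzodioxole-5-carboxylate | COc1c(C(=O)O[C@@H]2CC(Cc3ccco3)=C(CO)C(=O)[C@@]2(C)O[Si](CC)(CC)CC)c(C)cc2OC(c3ccccc3)(c3ccccc3)Oc12 | intermediate
19 | (1R,2S)-5-[(3Z)-2,5-dioxopent-3-en-1-yl]-4-(hydroxymethyl)-2-methyl-3-oxo-2-[(triethylsilyl)oxy]cyclohex-4-en-1-yl 4-methoxy-6-methyl-2,2-diphenyl-1,3-benzodioxole-5-carboxylate | COc1c(C(=O)O[C@@H]2CC(CC(=O)/C=C\C=O)=C(CO)C(=O)[C@@]2(C)O[Si](CC)(CC)CC)c(C)cc2OC(c3ccccc3)(c3ccccc3)Oc12 | intermediate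
20 | (1R,2S)-5-[(3E)-2,5-dioxopent-3-en-1-yl]-4-(hydroxymethyl)-2-methyl-3-oxo-2-[(triethylsilyl)oxy]cyclohex-4-en-1-yl 4-methoxy-6-methyl-2,2-diphenyl-1,3-benzodioxole-5-carboxylate | COc1c(C(=O)O[C@@H]2CC(CC(=O)/C=C/C=O)=C(CO)C(=O)[C@@]2(C)O[Si](CC)(CC)CC)c(C)cc2OC(c3ccccc3)(c3ccccc3)Oc12 | intermediate
21 | (6R,7S)-7-methyl-8-oxo-3-[(1E)-3-oxoprop-1-en-1-yl]-7-[(triethylsilyl)oxy]-5,6,7,8-tetrahydro-1H-isochromen-6-yl 4-methoxy-6-methyl-2,2-diphenyl-1,3-benzodioxole-5-carboxylate | COc1c(C(=O)O[C@@H]2CC3=C(COC(/C=C/C=O)=C3)C(=O)[C@@]2(C)O[Si](CC)(CC)CC)c(C)cc2OC(c3ccccc3)(c3ccccc3)Oc12 | intermediate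
22 | (2E)-3-[(6R,7S)-6-{[(4-methoxy-6-methyl-2,2-diphenyl-1,3-benzodioxol-5-yl)carbonyl]oxy}-7-methyl-8-oxo-7-[(triethylsilyl)oxy]-5,6,7,8-tetrahydro-1H-isochromen-3-yl]prop-2-enoic acid | COc1c(C(=O)O[C@@H]2CC3=C(COC(/C=C/C(=O)O)=C3)C(=O)[C@@]2(C)O[Si](CC)(CC)CC)c(C)cc2OC(c3ccccc3)(c3ccccc3)Oc12 | intermediate
23 | (2E)-3-[(6R,7S)-6-[(3,4-dihydroxy-2-methoxy-6-methylbenzoyl)oxy]-7-hydroxy-7-methyl-8-oxo-5,6,7,8-tetrahydro-1H-isochromen-3-yl]prop-2-enoic acid | COc1c(O)c(O)cc(C)c1C(=O)O[C@@H]1CC2=C(COC(/C=C/C(=O)O)=C2)C(=O)[C@@]1(C)O | target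

**Step count and risks**
Total steps: 13. Longest linear sequence: 11 (steps 1–4, then 7–13); the chain from enynol 6 is 9 steps.

Steps most likely to fail, each with a fallback:

Step 10 (enolate–alkyne ring closure with CH2O trapping). The enolate may add too slowly to the unactivated furyl alkyne, or base may cause vinylogous loss of the C6 carboxylate once the enone exists. The fallback closes ring A by a radical instead of an anion. Setting out from 15, KN(SiMe3)2/Me3SiCl (THF, −78 °C) gives the trimethylsilyl enol ether F1. NBS (THF, −78 °C) converts it into the α-bromo ketone F2. Bu3SnH/AIBN (slow addition, benzene, 80 °C) then cyclises the electrophilic α-keto radical 6-exo-dig onto the electron-rich furyl alkyne to give the β,γ-unsaturated ketone F3. Kinetic α-deprotonation of F3 (LiN(SiMe3)2, THF, −78 °C), CH2O and DABCO isomerisation return to the route at 18.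

Step 7 (epoxide opening by the hindered carboxylate). The bulky benzoate may react too slowly at the hindered secondary carbon. The fallback uses a small nucleophile and then transfers the acyl group. Setting out from 11, CsOAc/AcOH (DMF, 90 °C) opens the epoxide with the same inversion to give the hydroxy acetate F4. K2CO3/MeOH gives the diol F5. Acid 5 is converted with (COCl)2/cat. DMF into the acid chloride F6, which (DMAP, Et3N, CH2Cl2, 40 °C) acylates only the secondary hydroxyl of F5, coming back to the route at 12.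

Step 11 (furan unveiling and ring B closure). The keto enal may undergo aldol-type self-condensation before ketalisation, or enal 21 may be too labile to carry into the chlorite oxidation. The fallback oxidises fully before closing the ring. Setting out from 18, the same NBS/NaHCO3 then pyridine treatment is followed in the same flask by NaClO2/NaH2PO4/2-methyl-2-butene. This gives the (E)-4-oxo-2-enoic acid F7, whose E geometry prevents lactol (pseudo-acid) formation. PPTS-catalysed cyclodehydration of F7 (4 Å MS, CH2Cl2) returns to the route at 22, bypassing 21 and step 12.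

**Further compounds**
F1 | step 10 | (4R,5S)-1-(furan-2-yl)-5-methyl-5-[(triethylsilyl)oxy]-6-[(trimethylsilyl)oxy]hept-6-en-1-yn-4-yl 4-methoxy-6-methyl-2,2-diphenyl-1,3-benzodioxole-5-carboxylate | COc1c(C(=O)O[C@H](CC#Cc2ccco2)[C@](C)(O[Si](CC)(CC)CC)C(=C)O[Si](C)(C)C)c(C)cc2OC(c3ccccc3)(c3ccccc3)Oc12
F2 | step 10 | (4R,5S)-7-bromo-1-(furan-2-yl)-5-methyl-6-oxo-5-[(triethylsilyl)oxy]hept-1-yn-4-yl 4-methoxy-6-methyl-2,2-diphenyl-1,3-benzodioxole-5-carboxylate | COc1c(C(=O)O[C@H](CC#Cc2ccco2)[C@](C)(O[Si](CC)(CC)CC)C(=O)CBr)c(C)cc2OC(c3ccccc3)(c3ccccc3)Oc12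
F3 | step 10 | (1R,2S)-5-(furan-2-ylmethylidene)-2-methyl-3-oxo-2-[(triethylsilyl)oxy]cyclohexyl 4-methoxy-6-methyl-2,2-diphenyl-1,3-benzodioxole-5-carboxylate (alkene isomers) | COc1c(C(=O)O[C@@H]2CC(=Cc3ccco3)CC(=O)[C@@]2(C)O[Si](CC)(CC)CC)c(C)cc2OC(c3ccccc3)(c3ccccc3)Oc12
F4 | step 7 | (4R,5R)-1-(furan-2-yl)-5-hydroxy-5-methylhepta-1,6-diyn-4-yl acetate | CC(=O)O[C@H](CC#Cc1ccco1)[C@](C)(O)C#C
F5 | step 7 | (4R,5R)-1-(furan-2-yl)-5-methylhepta-1,6-diyne-4,5-diol | O[C@H](CC#Cc1ccco1)[C@](C)(O)C#C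
F6 | step 7 | 4-methoxy-6-methyl-2,2-diphenyl-1,3-benzodioxole-5-carbonyl chloride | COc1c(C(Cl)=O)c(C)cc2OC(c3ccccc3)(c3ccccc3)Oc12
F7 | step 11 | (2E)-5-[(4S,5R)-2-(hydroxymethyl)-5-{[(4-methoxy-6-methyl-2,2-diphenyl-1,3-benzodioxol-5-yl)carbonyl]oxy}-4-methyl-3-oxo-4-[(triethylsilyl)oxy]cyclohex-1-en-1-yl]-4-oxopent-2-enoic acid | COc1c(C(=O)O[C@@H]2CC(CC(=O)/C=C/C(=O)O)=C(CO)C(=O)[C@@]2(C)O[Si](CC)(CC)CC)c(C)cc2OC(c3ccccc3)(c3ccccc3)Oc12
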